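## Structural features

The target is a flavonol: a 4H-chromen-4-one in which benzo ring A is fused to pyranone ring C across C4a–C8a, with a catechol-derived ring B attached through the single C2–C1′ bond. Every carbon is sp2 and there is no stereocentre, so nothing has to be set or kept in three dimensions. Five oxygens sit on the periphery: the enolic O3 and the ring B oxygen O3′ carry sulfate monoesters, while O5, O7 and O4′ are free phenols. The sulfate monoesters are the fragile groups. They hydrolyse under acid, are stable only as salts, and must therefore be introduced late and followed only by neutral chemistry. The real difficulty is not the skeleton but telling five hydroxyls apart, above all O3′ from its neighbour O4′ and O3 from the ring A phenols. This is best settled while the fragments are made, not on the assembled flavonol. The key step uses two features. Ring C, with its C3 oxygen and a carboxyl carbon on the future C8a, is the skeleton of comenic acid, whose C5=C6 bond becomes the C4a–C8a ring fusion. Ring A is a resorcinol whose oxygen-bearing carbons C5 and C7 stand 1,3 to each other, exactly where a ketene carbonyl carbon and an ynol ether carbon end up in a vinylketene–alkyne benzannulation.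

## Logic of the disconnections

28 back to 27: the three benzyl–oxygen bonds at O4′, O5 and O7 are cut. The phenols must be unveiled after sulfation, and only a neutral method spares the O–S bonds. The gain is that the last step becomes a hydrogenolysis with no selectivity question. The forward step must leave the sulfates and the C2=C3 bond untouched.

27 back to 26: the two O–S bonds at O3 and O3′ are cut. Sulfation cannot choose among five hydroxyls, so 26 may have only these two free. The forward step must drive sulfation to completion at the hindered enolic O3.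

26 back to 25 and 24: the two acetal groups on O3 and O3′ and the benzyl ethers on O5 and O7 are exchanged for free hydroxyls. Acid-labile acetals mark the future sulfate sites and hydrogenolysis-labile ethers mark the future phenols, so the two sets never compete. The demands are benzylation of the hydrogen-bonded 5-OH of 24 and acetal cleavage in 25 without loss of the chelated 5-O-benzyl ether.

24 back to 23: the C6–Si and O7–Si bonds are restored. Both silicon atoms are spectators inherited from 10, where they make the ynol ether stable and handleable. The forward step must remove them without an acid strong enough to strip the acetals, otherwise the differentiation of O3 and O3′ is lost.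

23 back to 18 and 10: the four ring A bonds C8–C8a, C7–C8, C5–C6 and C4a–C5 are cut in one operation. This removes the whole resorcinol ring and leaves a monocyclic pyranone plus a two-carbon alkyne. The forward cascade must deliver one regiochemistry in the ketene–alkyne addition and fuse the new ring only across the pyranone C5=C6 bond.

18 back to 16: the bond between the acyl carbon (future C5) and the diazo carbon (future C8) is cut, giving a carboxylic acid. The forward step must attach the diazomethyl carbon without cycloaddition of the diazo reagent to the electron-poor pyranone.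

16 back to 14 and 6: the C2–C1′ bond is cut, which separates ring B with its protecting pattern from ring C. The forward cross-coupling, followed by ester hydrolysis through 15, must tolerate a base-sensitive β-bromo enone.

14 back to 13, 12 and 11: the acetal O–C bond, the C–Br bond and the ester O–CH3 bond are cut in turn. The bromine is needed next to the hydroxyl of 12, which the enol itself directs.

6 back to 5, 4, 2 and 1: the C–B bond, the acetal O–C bond and the C–Br bond are cut. Here a correction is needed. Bromination of 1 itself would go para to the free hydroxyl and would give a ring B with the acetal and benzyl groups interchanged, placing the sulfate on O4′. The hydroxyl is therefore first masked as the weakly donating acetate 2, so that bromine enters para to the benzyloxy group (3), and the acetate is then exchanged for the acetal (4 to 5).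

10 back to 7: the alkyne C–O bond and the O–Si bond are cut. The forward step must oxidise the acetylide to the ynolate and silylate it on oxygen, not on carbon.

## Other disconnections considered

Alternative 1: The cut is the O1–C8a bond of ring C. In the forward sense the racemic furylcarbinol A1 would be oxidised at an anode in methanol with a bromide mediator and then treated with mild aqueous acid, so that the carbinol oxygen closes onto the former furan carbon and gives the dihydropyranone A2 (an Achmatowicz rearrangement).
- In its favour: the aryl–C2 bond of A1 would come from a simple carbonyl addition, so the bromination, borylation and palladium coupling of the chosen plan are not needed. On this count, and in using electricity in place of a stoichiometric oxidant, it is the better of the two.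
- Its key step is a broadly used ring expansion and carries less mechanistic risk than a benzannulation on an untested pyranone. Here too it is at least the equal.
- Against it: A2 has a ketone at C3 but no oxygen at C4, an sp3 C2 that must later be flattened, and a hemiacetal hydroxyl instead of a carbon handle at the future C8a.
- Several redox steps would be needed to reach a 3-oxy-4-pyranone, and ring A with its two phenols would still be entirely missing. The alternative therefore builds what 11 supplies by purchase and leaves the harder half of the skeleton open.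
- Comparison: both plans treat ring C as the core, but the step economy of this one would be clearly worse.

Alternative 2: The cut is C4–C4a. In the forward sense the acrylic acid A3, whose aryloxy group stands cis to the carboxyl, would be activated as a mixed anhydride and would acylate its 3,5-bis(benzyloxy)phenoxy ring ortho to the ether oxygen, closing ring C to give A4 (an intramolecular Friedel–Crafts acylation).
- In its favour: ring A would arrive complete and already benzylated, and its two ortho positions are equivalent, so regiochemistry is as secure as in the chosen plan.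
- A4 is the allyl counterpart of 25, so only deallylation, sulfation and hydrogenolysis would remain. That is three steps after the key step against five here, with no silicon to remove. On step economy and convergence this alternative is the better one.
- Its ring closure is a classical chromone synthesis, and its mechanistic certainty is at least equal.
- Against it: A3 is a tetrasubstituted enol ether whose geometry must be controlled or allowed to equilibrate. The acidic acylation conditions would also threaten electron-rich benzyl and allyl ethers through cleavage, C-benzyl migration or intermolecular acylation.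
- Comparison: the chosen plan is kept because it builds the resorcinol ring with both oxygens differentiated from the outset (free 5-OH, silylated 7-O) and uses the ring C handle of 11 directly. On paper, alternative 2 would probably be shorter.

Alternative 3: The cuts are C1′–C2′ and C5′–C6′. In the forward sense the 2-ethynylchromone A5 and the silyloxydiene A6 would combine in a (4+2) cycloaddition (Diels–Alder) to give the cyclohexa-1,4-diene A7, which would be aromatised later.
- In its favour: rings A and C would be complete, with 5,7-benzyl and 3-acetal protection already in place, and the reaction needs no metal.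
- The enol ether double bond of A7 lies between C3′ and C4′, so an enol ether oxidation could bring in the C3′ oxygen separately from the C4′ oxygen. In the logic of telling O3′ from O4′ this is the equal of the chosen plan.
- Against it: the alternative constructs a benzene ring that compound 1 offers ready-made with both oxygens.
- A7 carries only one of the two ring B oxygens and lies two oxidation levels below the arene.
- The alkyne of A5 is only moderately activated, so forcing thermal conditions, diene self-reaction and enol ether hydrolysis would be concerns.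
- Comparison: the pericyclic step is simpler than the four-bond cascade chosen here, but the step count to the target would be the highest of all four plans.

Key step: step 11

Assumption: the sulfate monoesters of 27 and 28 are drawn as neutral hydrogen sulfates, as in the target structure; in the flask they would be handled as their disodium salts, which are the stable form.

## Route

Step 1
Reactants: 1 2-(benzyloxy)phenol
Product: 2 2-(benzyloxy)phenyl acetate
Conditions: Ac2O, pyridine, DMAP (cat.), CH2Cl2, 0 °C→rt
Reagents that add atoms: acetic anhydride, CC(=O)OC(C)=O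
Why: Nucleophile-catalysed O-acylation of a phenol; the acetate lowers the donor strength of this oxygen so that the benzyloxy group alone directs the next step.

Step 2
Reactants: 2 2-(benzyloxy)phenyl acetate
Product: 4 2-(benzyloxy)-5-bromophenol, via 2-(benzyloxy)-5-bromophenyl acetate 3 (not isolated)
Conditions: NBS, MeCN, rt→50 °C; aq. Na2S2O3; then K2CO3, MeOH, rt
Reagents that add atoms: N-bromosuccinimide, O=C1CCC(=O)N1Br
Why: Electrophilic aromatic bromination should go para to the stronger donor, the benzyloxy group, as it does for aryl ether acetates of this type; transesterification with methanol then frees the phenol. Bromination of the free phenol 1 would have gone para to the hydroxyl and given the wrong ring B pattern.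

Step 3
Reactants: 4 2-(benzyloxy)-5-bromophenol
Product: 5 1-(benzyloxy)-4-bromo-2-(methoxymethoxy)benzene
Conditions: MOMCl, iPr2NEt, CH2Cl2, 0 °C→rt
Reagents that add atoms: chloromethyl methyl ether, COCCl
Why: O-alkylation of the phenol with an α-chloro ether; the acetal marks the oxygen that will later be sulfated.

Step 4
Reactants: 5 1-(benzyloxy)-4-bromo-2-(methoxymethoxy)benzene
Product: 6 2-[4-(benzyloxy)-3-(methoxymethoxy)phenyl]-4,4,5,5-tetramethyl-1,3,2-dioxaborolane
Conditions: B2pin2, Pd(dppf)Cl2 (3 mol %), KOAc, 1,4-dioxane, 90 °C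
Reagents that add atoms: bis(pinacolato)diboron, CC1(C)OB(OC1(C)C)B1OC(C)(C)C(C)(C)O1
Why: Miyaura borylation: zerovalent palladium inserts into the aryl–bromine bond and acetate-assisted transmetalation from the diboron gives the boronic ester; benzyl ether and acetal are inert.

Step 5
Reactants: 7 trimethylsilylacetylene
Product: 10 triisopropyl[(trimethylsilyl)ethynyloxy]silane, via lithium (trimethylsilyl)acetylide 8 (not isolated), via lithium 2-(trimethylsilyl)ethynolate 9 (not isolated)
Conditions: n-BuLi, THF, −78 °C; LiOOtBu (from tBuOOH + LiHMDS), THF, −78→0 °C; TIPSOTf, −78 °C→rt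
Reagents that add atoms: tert-butyl hydroperoxide, CC(C)(C)OO; triisopropylsilyl trifluoromethanesulfonate, CC(C)[Si](C(C)C)(C(C)C)OS(=O)(=O)C(F)(F)F
Why: Electrophilic oxygenation of the acetylide by the lithium peroxide gives the ynolate, a known route to silyl ynol ethers; the bulky, hard silyl triflate should silylate on oxygen and not on carbon.

Step 6
Reactants: 11 comenic acid
Product: 12 methyl 5-hydroxy-4-oxo-4H-pyran-2-carboxylate
Conditions: MeOH, H2SO4 (cat.), reflux
Reagents that add atoms: methanol, CO
Why: Fischer esterification; the ester keeps the carboxyl carbon (future C5) masked through bromination, protection and coupling.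

Step 7
Reactants: 12 methyl 5-hydroxy-4-oxo-4H-pyran-2-carboxylate
Product: 13 methyl 6-bromo-5-hydroxy-4-oxo-4H-pyran-2-carboxylate
Conditions: NBS, MeCN, 0 °C→rt
Reagents that add atoms: N-bromosuccinimide, O=C1CCC(=O)N1Br
Why: Electrophilic bromination of the enol: the C5 hydroxyl activates the adjacent C6, the known site of halogenation of comenic acid derivatives, while C3 is deactivated by the ester.

Step 8
Reactants: 13 methyl 6-bromo-5-hydroxy-4-oxo-4H-pyran-2-carboxylate
Product: 14 methyl 6-bromo-5-(methoxymethoxy)-4-oxo-4H-pyran-2-carboxylate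
Conditions: MOMCl, iPr2NEt, CH2Cl2, 0 °C→rt
Reagents that add atoms: chloromethyl methyl ether, COCCl
Why: O-alkylation of the acidic enolic hydroxyl; the same acetal as on ring B, so that both future sulfate sites are unmasked together later.

Step 9
Reactants: 14 methyl 6-bromo-5-(methoxymethoxy)-4-oxo-4H-pyran-2-carboxylate; 6 2-[4-(benzyloxy)-3-(methoxymethoxy)phenyl]-4,4,5,5-tetramethyl-1,3,2-dioxaborolane
Product: 16 6-[4-(benzyloxy)-3-(methoxymethoxy)phenyl]-5-(methoxymethoxy)-4-oxo-4H-pyran-2-carboxylic acid, via coupled methyl ester 15 (not isolated)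
Conditions: Pd(dppf)Cl2 (5 mol %), K3PO4, 1,4-dioxane/H2O, 80 °C; then LiOH, THF/H2O, 0 °C→rt; 1 M HCl to pH 3, 0 °C
Reagents that add atoms: lithium hydroxide, [Li+].[OH-]
Why: Suzuki–Miyaura coupling at the β-bromo enone carbon, which is activated for oxidative addition, forms C2–C1′. The electron-poor ester would partly hydrolyse under the aqueous base anyway, so hydrolysis is completed in the same flask with cold hydroxide to converge on one product without opening the pyranone.

Step 10
Reactants: 16 6-[4-(benzyloxy)-3-(methoxymethoxy)phenyl]-5-(methoxymethoxy)-4-oxo-4H-pyran-2-carboxylic acid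
Product: 18 2-[4-(benzyloxy)-3-(methoxymethoxy)phenyl]-6-(2-diazoacetyl)-3-(methoxymethoxy)-4H-pyran-4-one, via ethyl carbonic mixed anhydride 17 (not isolated)
Conditions: ClCO2Et, Et3N, THF, −15 °C; then TMSCHN2 (2 M in hexanes), MeCN, 0 °C→rt; aq. NaHCO3
Reagents that add atoms: (trimethylsilyl)diazomethane, C[Si](C)(C)C=[N+]=[N-]
Why: C-acylation of the silyl diazoalkane by the mixed anhydride (Arndt–Eistert-type activation), with loss of the silyl group on work-up. The activation is base-buffered so no hydrogen chloride reaches the acetals, and the non-explosive silyl reagent replaces diazomethane.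

Step 11
Reactants: 18 2-[4-(benzyloxy)-3-(methoxymethoxy)phenyl]-6-(2-diazoacetyl)-3-(methoxymethoxy)-4H-pyran-4-one; 10 triisopropyl[(trimethylsilyl)ethynyloxy]silane
Product: 23 2-[4-(benzyloxy)-3-(methoxymethoxy)phenyl]-5-hydroxy-3-(methoxymethoxy)-7-(triisopropylsilyloxy)-6-(trimethylsilyl)-4H-chromen-4-one, via pyranonylketene 19 (not isolated), via cyclobutenone 20 (not isolated), via dienylketene 21 (not isolated), via keto tautomer 22 (not isolated)
Conditions: 10 (1.5 equiv), hν (blue LEDs, ca. 450 nm), ClCH2CH2Cl, rt, degassed; then 80 °C, dark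
Reagents that add atoms: none
Why: Excitation of the diazo n–π* band expels N2 and triggers Wolff rearrangement, in which the pyranonyl carbon (future C8a) migrates to the diazo carbon (future C8) and gives ketene 19, a vinylketene by virtue of the pyranone C5=C6 bond. The electron-rich ynol ether 10 adds across the ketene C=C bond in a (2+2) cycloaddition: its silyl-bearing carbon, the nucleophilic end remote from oxygen, bonds to the ketene carbonyl carbon (C5–C6) and its oxygen-bearing carbon bonds to the ketene CH (C7–C8), giving cyclobutenone 20. On warming, 20 opens by a reversible four-electron conrotatory cleavage to dienylketene 21, and the isomer with ketene and pyranone cis closes ring A by a six-electron disrotatory electrocyclization (C4a–C5) to 22, which enolises at once to the hydrogen-bonded C5 phenol of 23. The closest known reaction type is the Danheiser benzannulation in its diazoketone (photochemical Wolff) variant, established for alkenyl and heteroaryl diazomethyl ketones and for silyloxyalkynes. No stereocentre is created in 23, because C4 of 20 and C4a of 22 are transient. The step needs regiocontrol in the (2+2) addition, which the polarisation of the ynol ether secures and the β-silicon effect of the C-silyl group reinforces, and a single site of ring fusion, which is secured because the pyranone C5=C6 bond is the only alkene conjugated with the ketene. Light near 450 nm is chosen because only the diazo chromophore should absorb there, so that the pyranone of 18 and the flavone of 23 stay unexcited.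

Step 12
Reactants: 23 2-[4-(benzyloxy)-3-(methoxymethoxy)phenyl]-5-hydroxy-3-(methoxymethoxy)-7-(triisopropylsilyloxy)-6-(trimethylsilyl)-4H-chromen-4-one
Product: 24 2-[4-(benzyloxy)-3-(methoxymethoxy)phenyl]-5,7-dihydroxy-3-(methoxymethoxy)-4H-chromen-4-one
Conditions: TBAF·3H2O (4 equiv), THF/MeOH, rt→50 °C
Reagents that add atoms: none
Why: Fluoride cleaves the aryl silyl ether; the resulting phloroglucinol-type phenoxide should be protonated at C6 by the protic medium (ipso to silicon, keto tautomer), and the α-silyl ketone so formed loses silicon to fluoride. Basic, acid-free conditions leave both acetals in place.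

Step 13
Reactants: 24 2-[4-(benzyloxy)-3-(methoxymethoxy)phenyl]-5,7-dihydroxy-3-(methoxymethoxy)-4H-chromen-4-one
Product: 25 5,7-bis(benzyloxy)-2-[4-(benzyloxy)-3-(methoxymethoxy)phenyl]-3-(methoxymethoxy)-4H-chromen-4-one
Conditions: BnBr, K2CO3, Bu4NI (cat.), DMF, 60 °C
Reagents that add atoms: benzyl bromide, BrCc1ccccc1
Why: Williamson etherification; the acidic 7-OH reacts readily, and the hydrogen-bonded 5-OH follows with excess reagent and heat, as in the exhaustive benzylation of 5-hydroxyflavones.

Step 14
Reactants: 25 5,7-bis(benzyloxy)-2-[4-(benzyloxy)-3-(methoxymethoxy)phenyl]-3-(methoxymethoxy)-4H-chromen-4-one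
Product: 26 5,7-bis(benzyloxy)-2-[4-(benzyloxy)-3-hydroxyphenyl]-3-hydroxy-4H-chromen-4-one
Conditions: HCl (2 M), MeOH/THF, rt→40 °C
Reagents that add atoms: none
Why: Acid-catalysed acetal exchange with methanol frees O3 and O3′; benzyl ethers tolerate dilute acid at this temperature. Partial loss of the chelated 5-O-benzyl group would be tolerable, since the 5-OH is the least reactive hydroxyl toward sulfation.

Step 15
Reactants: 26 5,7-bis(benzyloxy)-2-[4-(benzyloxy)-3-hydroxyphenyl]-3-hydroxy-4H-chromen-4-one
Product: 27 5,7-bis(benzyloxy)-2-[4-(benzyloxy)-3-(sulfooxy)phenyl]-4-oxo-4H-chromen-3-yl hydrogen sulfate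
Conditions: SO3·pyridine (8 equiv), pyridine, rt→45 °C; aq. NaHCO3; reversed-phase C18 (disodium salt)
Reagents that add atoms: sulfur trioxide–pyridine complex, O=S(=O)([O-])[n+]1ccccc1
Why: O-sulfonation of the only two free hydroxyls by the amine-stabilised SO3 donor, the standard way to make flavonoid sulfates; basic work-up keeps the monoesters as salts.

Step 16
Reactants: 27 5,7-bis(benzyloxy)-2-[4-(benzyloxy)-3-(sulfooxy)phenyl]-4-oxo-4H-chromen-3-yl hydrogen sulfate
Product: 28 quercetin 3,3′-bissulfate (5,7-dihydroxy-2-[4-hydroxy-3-(sulfooxy)phenyl]-4-oxo-4H-chromen-3-yl hydrogen sulfate)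
Conditions: H2 (1 atm), Pd/C (10 %), MeOH/H2O, rt
Reagents that add atoms: none
Why: Catalytic hydrogenolysis of the three benzyl ethers under neutral conditions; sulfate salts and the tetrasubstituted C2=C3 bond of the flavonol should survive.

## Compound list

1 | 2-(benzyloxy)phenol | Oc1ccccc1OCc1ccccc1 | starting material
2 | 2-(benzyloxy)phenyl acetate | CC(=O)Oc1ccccc1OCc1ccccc1 | intermediate
3 | 2-(benzyloxy)-5-bromophenyl acetate | CC(=O)Oc1cc(Br)ccc1OCc1ccccc1 | intermediate (not isolated)
4 | 2-(benzyloxy)-5-bromophenol | Oc1cc(Br)ccc1OCc1ccccc1 | intermediate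
5 | 1-(benzyloxy)-4-bromo-2-(methoxymethoxy)benzene | COCOc1cc(Br)ccc1OCc1ccccc1 | intermediate
6 | 2-[4-(benzyloxy)-3-(methoxymethoxy)phenyl]-4,4,5,5-tetramethyl-1,3,2-dioxaborolane | COCOc1cc(B2OC(C)(C)C(C)(C)O2)ccc1OCc1ccccc1 | intermediate
7 | trimethylsilylacetylene | C#C[Si](C)(C)C | starting material
8 | lithium (trimethylsilyl)acetylide | [Li]C#C[Si](C)(C)C | intermediate (not isolated)
9 | lithium 2-(trimethylsilyl)ethynolate | [Li]OC#C[Si](C)(C)C | intermediate (not isolated)
10 | triisopropyl[(trimethylsilyl)ethynyloxy]silane | C[Si](C)(C)C#CO[Si](C(C)C)(C(C)C)C(C)C | intermediate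
11 | comenic acid (5-hydroxy-4-oxo-4H-pyran-2-carboxylic acid) | O=C(O)c1cc(=O)c(O)co1 | starting material
12 | methyl 5-hydroxy-4-oxo-4H-pyran-2-carboxylate | COC(=O)c1cc(=O)c(O)co1 | intermediate
13 | methyl 6-bromo-5-hydroxy-4-oxo-4H-pyran-2-carboxylate | COC(=O)c1cc(=O)c(O)c(Br)o1 | intermediate
14 | methyl 6-bromo-5-(methoxymethoxy)-4-oxo-4H-pyran-2-carboxylate | COCOc1c(Br)oc(C(=O)OC)cc1=O | intermediate
15 | methyl 6-[4-(benzyloxy)-3-(methoxymethoxy)phenyl]-5-(methoxymethoxy)-4-oxo-4H-pyran-2-carboxylate | COC(=O)c1cc(=O)c(OCOC)c(-c2ccc(OCc3ccccc3)c(OCOC)c2)o1 | intermediate (not isolated)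
16 | 6-[4-(benzyloxy)-3-(methoxymethoxy)phenyl]-5-(methoxymethoxy)-4-oxo-4H-pyran-2-carboxylic acid | OC(=O)c1cc(=O)c(OCOC)c(-c2ccc(OCc3ccccc3)c(OCOC)c2)o1 | intermediate
17 | 6-[4-(benzyloxy)-3-(methoxymethoxy)phenyl]-5-(methoxymethoxy)-4-oxo-4H-pyran-2-carboxylic ethyl carbonic anhydride | CCOC(=O)OC(=O)c1cc(=O)c(OCOC)c(-c2ccc(OCc3ccccc3)c(OCOC)c2)o1 | intermediate (not isolated)
18 | 2-[4-(benzyloxy)-3-(methoxymethoxy)phenyl]-6-(2-diazoacetyl)-3-(methoxymethoxy)-4H-pyran-4-one | [N-]=[N+]=CC(=O)c1cc(=O)c(OCOC)c(-c2ccc(OCc3ccccc3)c(OCOC)c2)o1 | intermediate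
19 | 2-[4-(benzyloxy)-3-(methoxymethoxy)phenyl]-3-(methoxymethoxy)-6-(2-oxoethenyl)-4H-pyran-4-one (pyranonylketene) | O=C=Cc1cc(=O)c(OCOC)c(-c2ccc(OCc3ccccc3)c(OCOC)c2)o1 | intermediate (not isolated)
20 | 4-{6-[4-(benzyloxy)-3-(methoxymethoxy)phenyl]-5-(methoxymethoxy)-4-oxo-4H-pyran-2-yl}-3-(triisopropylsilyloxy)-2-(trimethylsilyl)cyclobut-2-en-1-one (racemic) | O=C1C([Si](C)(C)C)=C(O[Si](C(C)C)(C(C)C)C(C)C)C1c1cc(=O)c(OCOC)c(-c2ccc(OCc3ccccc3)c(OCOC)c2)o1 | intermediate (not isolated)
21 | 4-{6-[4-(benzyloxy)-3-(methoxymethoxy)phenyl]-5-(methoxymethoxy)-4-oxo-4H-pyran-2-yl}-3-(triisopropylsilyloxy)-2-(trimethylsilyl)buta-1,3-dien-1-one (dienylketene; ketenyl carbon and pyranonyl cis) | O=C=C([Si](C)(C)C)/C(O[Si](C(C)C)(C(C)C)C(C)C)=C\c1cc(=O)c(OCOC)c(-c2ccc(OCc3ccccc3)c(OCOC)c2)o1 | intermediate (not isolated)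
22 | 2-[4-(benzyloxy)-3-(methoxymethoxy)phenyl]-3-(methoxymethoxy)-7-(triisopropylsilyloxy)-6-(trimethylsilyl)-4aH-chromene-4,5-dione (keto tautomer of 23; racemic) | O=C1C(OCOC)=C(c2ccc(OCc3ccccc3)c(OCOC)c2)OC2=CC(O[Si](C(C)C)(C(C)C)C(C)C)=C([Si](C)(C)C)C(=O)C12 | intermediate (not isolated)
23 | 2-[4-(benzyloxy)-3-(methoxymethoxy)phenyl]-5-hydroxy-3-(methoxymethoxy)-7-(triisopropylsilyloxy)-6-(trimethylsilyl)-4H-chromen-4-one | O=c1c(OCOC)c(-c2ccc(OCc3ccccc3)c(OCOC)c2)oc2cc(O[Si](C(C)C)(C(C)C)C(C)C)c([Si](C)(C)C)c(O)c12 | intermediate
24 | 2-[4-(benzyloxy)-3-(methoxymethoxy)phenyl]-5,7-dihydroxy-3-(methoxymethoxy)-4H-chromen-4-one | O=c1c(OCOC)c(-c2ccc(OCc3ccccc3)c(OCOC)c2)oc2cc(O)cc(O)c12 | intermediate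
25 | 5,7-bis(benzyloxy)-2-[4-(benzyloxy)-3-(methoxymethoxy)phenyl]-3-(methoxymethoxy)-4H-chromen-4-one | O=c1c(OCOC)c(-c2ccc(OCc3ccccc3)c(OCOC)c2)oc2cc(OCc3ccccc3)cc(OCc3ccccc3)c12 | intermediate
26 | 5,7-bis(benzyloxy)-2-[4-(benzyloxy)-3-hydroxyphenyl]-3-hydroxy-4H-chromen-4-one | O=c1c(O)c(-c2ccc(OCc3ccccc3)c(O)c2)oc2cc(OCc3ccccc3)cc(OCc3ccccc3)c12 | intermediate
27 | 5,7-bis(benzyloxy)-2-[4-(benzyloxy)-3-(sulfooxy)phenyl]-4-oxo-4H-chromen-3-yl hydrogen sulfate | O=c1c(OS(=O)(=O)O)c(-c2ccc(OCc3ccccc3)c(OS(=O)(=O)O)c2)oc2cc(OCc3ccccc3)cc(OCc3ccccc3)c12 | intermediate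
28 | quercetin 3,3′-bissulfate | O=c1c(OS(=O)(=O)O)c(-c2ccc(O)c(OS(=O)(=O)O)c2)oc2cc(O)cc(O)c12 | target

## Step count and least certain steps

Total step count: 16. Longest linear sequence: 12 steps (from 1 through steps 1–4 and 9–16); the arm from 11 has 11 steps and the arm from 7 has 7.

Step 11 (key step). The ketene may be consumed by pathways other than the (2+2) addition, such as dimerisation or capture by adventitious nucleophiles. The thermal stage may also stall before the six-electron closure, because a pyranone double bond has not been used as the vinyl partner before. Secondary photochemistry of the pyranone would be a further loss if the light is not confined to the diazo band. The fallback abandons the benzannulation for a chalcone route and sets out from 5: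
- Bromine–lithium exchange of 5 (n-BuLi, THF, −78 °C) and formylation with DMF would give 4-(benzyloxy)-3-(methoxymethoxy)benzaldehyde F1.
- Claisen–Schmidt condensation of F1 with purchased 1-[2,4-bis(benzyloxy)-6-hydroxyphenyl]ethanone (CC(=O)c1c(O)cc(OCc2ccccc2)cc1OCc1ccccc1; KOH, EtOH) would give (E)-1-[2,4-bis(benzyloxy)-6-hydroxyphenyl]-3-[4-(benzyloxy)-3-(methoxymethoxy)phenyl]prop-2-en-1-one F2.
- Algar–Flynn–Oyamada oxidation (H2O2, NaOH, MeOH/THF) would close ring C with the C3 hydroxyl in place, giving 5,7-bis(benzyloxy)-2-[4-(benzyloxy)-3-(methoxymethoxy)phenyl]-3-hydroxy-4H-chromen-4-one F3.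
- Acetal cleavage (HCl, MeOH/THF) would bring the sequence back to the route at 26.

Step 10. The diazoalkane may add as a 1,3-dipole across the doubly activated pyranone double bond next to the acyl group, or acylation of the weakly nucleophilic silyl diazoalkane may be slow enough for the mixed anhydride to decompose. The fallback avoids diazoalkane reagents altogether and sets out from 16:
- Amide coupling with N,O-dimethylhydroxylamine hydrochloride (EDC·HCl, iPr2NEt) would give 6-[4-(benzyloxy)-3-(methoxymethoxy)phenyl]-N-methoxy-5-(methoxymethoxy)-N-methyl-4-oxo-4H-pyran-2-carboxamide F4.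
- MeMgBr at −78 °C would give 6-acetyl-2-[4-(benzyloxy)-3-(methoxymethoxy)phenyl]-3-(methoxymethoxy)-4H-pyran-4-one F5.
- Enolisation with LiHMDS and acylation with 2,2,2-trifluoroethyl trifluoroacetate would give 1-{6-[4-(benzyloxy)-3-(methoxymethoxy)phenyl]-5-(methoxymethoxy)-4-oxo-4H-pyran-2-yl}-4,4,4-trifluorobutane-1,3-dione F6, used without isolation.
- Detrifluoroacetylative diazo transfer with 4-acetamidobenzenesulfonyl azide (Et3N, H2O, MeCN) would return to the route at 18.

Step 12. Ipso-protodesilylation at C6 may remain incomplete under fluoride alone, and forcing it with acid would bring loss of the acetal groups and with it the distinction between O3/O3′ and O5/O7. The fallback keeps the carbon-bound silicon until acid is wanted anyway and leaves the chelated 5-OH unprotected; it sets out from 23: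
- One equivalent of TBAF buffered with AcOH (THF, 0 °C) would remove only the oxygen-bound silyl group, giving 2-[4-(benzyloxy)-3-(methoxymethoxy)phenyl]-5,7-dihydroxy-3-(methoxymethoxy)-6-(trimethylsilyl)-4H-chromen-4-one F7.
- Selective alkylation of the acidic 7-OH (BnBr, K2CO3, acetone, rt) would give 7-(benzyloxy)-2-[4-(benzyloxy)-3-(methoxymethoxy)phenyl]-5-hydroxy-3-(methoxymethoxy)-6-(trimethylsilyl)-4H-chromen-4-one F8.
- HCl in MeOH would cleave both acetals and the aryl–silicon bond together, giving 7-(benzyloxy)-2-[4-(benzyloxy)-3-hydroxyphenyl]-3,5-dihydroxy-4H-chromen-4-one F9.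
- SO3·pyridine in limited excess at rt should sulfate O3 and O3′ and leave the hydrogen-bonded 5-OH, giving 7-(benzyloxy)-2-[4-(benzyloxy)-3-(sulfooxy)phenyl]-5-hydroxy-4-oxo-4H-chromen-3-yl hydrogen sulfate F10.
- Hydrogenolysis (H2, Pd/C) would rejoin the route at 28.

Step 15. Sulfation may stop at the monosulfate because the enolic O3 is flanked by the aryl group and the carbonyl, and the monoesters may hydrolyse during isolation of a very polar, non-chromatographable salt. The fallback installs the sulfates as neutral, protected diesters and sets out from 26: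
- 2,2,2-Trichloroethyl chlorosulfate with Et3N and DMAP in THF would give 5,7-bis(benzyloxy)-2-{4-(benzyloxy)-3-[(2,2,2-trichloroethoxy)sulfonyloxy]phenyl}-4-oxo-4H-chromen-3-yl 2,2,2-trichloroethyl sulfate F11, which can be purified on silica.
- Reductive removal of the trichloroethyl groups (Zn, HCO2NH4, MeOH) would return to the route at 27.

## Further compounds

F1 | step 11 | 4-(benzyloxy)-3-(methoxymethoxy)benzaldehyde | O=Cc1ccc(OCc2ccccc2)c(OCOC)c1
F2 | step 11 | (E)-1-[2,4-bis(benzyloxy)-6-hydroxyphenyl]-3-[4-(benzyloxy)-3-(methoxymethoxy)phenyl]prop-2-en-1-one | O=C(/C=C/c1ccc(OCc2ccccc2)c(OCOC)c1)c1c(O)cc(OCc2ccccc2)cc1OCc1ccccc1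
F3 | step 11 | 5,7-bis(benzyloxy)-2-[4-(benzyloxy)-3-(methoxymethoxy)phenyl]-3-hydroxy-4H-chromen-4-one | O=c1c(O)c(-c2ccc(OCc3ccccc3)c(OCOC)c2)oc2cc(OCc3ccccc3)cc(OCc3ccccc3)c12
F4 | step 10 | 6-[4-(benzyloxy)-3-(methoxymethoxy)phenyl]-N-methoxy-5-(methoxymethoxy)-N-methyl-4-oxo-4H-pyran-2-carboxamide | CON(C)C(=O)c1cc(=O)c(OCOC)c(-c2ccc(OCc3ccccc3)c(OCOC)c2)o1
F5 | step 10 | 6-acetyl-2-[4-(benzyloxy)-3-(methoxymethoxy)phenyl]-3-(methoxymethoxy)-4H-pyran-4-one | CC(=O)c1cc(=O)c(OCOC)c(-c2ccc(OCc3ccccc3)c(OCOC)c2)o1
F6 | step 10 | 1-{6-[4-(benzyloxy)-3-(methoxymethoxy)phenyl]-5-(methoxymethoxy)-4-oxo-4H-pyran-2-yl}-4,4,4-trifluorobutane-1,3-dione | O=C(CC(=O)C(F)(F)F)c1cc(=O)c(OCOC)c(-c2ccc(OCc3ccccc3)c(OCOC)c2)o1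
F7 | step 12 | 2-[4-(benzyloxy)-3-(methoxymethoxy)phenyl]-5,7-dihydroxy-3-(methoxymethoxy)-6-(trimethylsilyl)-4H-chromen-4-one | O=c1c(OCOC)c(-c2ccc(OCc3ccccc3)c(OCOC)c2)oc2cc(O)c([Si](C)(C)C)c(O)c12
F8 | step 12 | 7-(benzyloxy)-2-[4-(benzyloxy)-3-(methoxymethoxy)phenyl]-5-hydroxy-3-(methoxymethoxy)-6-(trimethylsilyl)-4H-chromen-4-one | O=c1c(OCOC)c(-c2ccc(OCc3ccccc3)c(OCOC)c2)oc2cc(OCc3ccccc3)c([Si](C)(C)C)c(O)c12
F9 | step 12 | 7-(benzyloxy)-2-[4-(benzyloxy)-3-hydroxyphenyl]-3,5-dihydroxy-4H-chromen-4-one | O=c1c(O)c(-c2ccc(OCc3ccccc3)c(O)c2)oc2cc(OCc3ccccc3)cc(O)c12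
F10 | step 12 | 7-(benzyloxy)-2-[4-(benzyloxy)-3-(sulfooxy)phenyl]-5-hydroxy-4-oxo-4H-chromen-3-yl hydrogen sulfate | O=c1c(OS(=O)(=O)O)c(-c2ccc(OCc3ccccc3)c(OS(=O)(=O)O)c2)oc2cc(OCc3ccccc3)cc(O)c12
F11 | step 15 | 5,7-bis(benzyloxy)-2-{4-(benzyloxy)-3-[(2,2,2-trichloroethoxy)sulfonyloxy]phenyl}-4-oxo-4H-chromen-3-yl 2,2,2-trichloroethyl sulfate | O=c1c(OS(=O)(=O)OCC(Cl)(Cl)Cl)c(-c2ccc(OCc3ccccc3)c(OS(=O)(=O)OCC(Cl)(Cl)Cl)c2)oc2cc(OCc3ccccc3)cc(OCc3ccccc3)c12
A1 | alternative 1 | [4-(benzyloxy)-3-(methoxymethoxy)phenyl](furan-2-yl)methanol (racemic) | OC(c1ccco1)c1ccc(OCc2ccccc2)c(OCOC)c1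
A2 | alternative 1 | 2-[4-(benzyloxy)-3-(methoxymethoxy)phenyl]-6-hydroxy-2H-pyran-3(6H)-one (racemic mixture of anomers) | O=C1C=CC(O)OC1c1ccc(OCc2ccccc2)c(OCOC)c1
A3 | alternative 2 | 2-(allyloxy)-3-[3-(allyloxy)-4-(benzyloxy)phenyl]-3-[3,5-bis(benzyloxy)phenoxy]prop-2-enoic acid (aryloxy cis to carboxyl) | OC(=O)/C(OCC=C)=C(\Oc1cc(OCc2ccccc2)cc(OCc2ccccc2)c1)c1ccc(OCc2ccccc2)c(OCC=C)c1
A4 | alternative 2 | 3-(allyloxy)-2-[3-(allyloxy)-4-(benzyloxy)phenyl]-5,7-bis(benzyloxy)-4H-chromen-4-one | O=c1c(OCC=C)c(-c2ccc(OCc3ccccc3)c(OCC=C)c2)oc2cc(OCc3ccccc3)cc(OCc3ccccc3)c12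
A5 | alternative 3 | 5,7-bis(benzyloxy)-2-ethynyl-3-(methoxymethoxy)-4H-chromen-4-one | C#Cc1oc2cc(OCc3ccccc3)cc(OCc3ccccc3)c2c(=O)c1OCOC
A6 | alternative 3 | 2-(tert-butyldimethylsilyloxy)buta-1,3-diene | C=CC(=C)O[Si](C)(C)C(C)(C)C
A7 | alternative 3 | 5,7-bis(benzyloxy)-2-[4-(tert-butyldimethylsilyloxy)cyclohexa-1,4-dien-1-yl]-3-(methoxymethoxy)-4H-chromen-4-one | CC(C)(C)[Si](C)(C)OC1=CCC(=CC1)c1oc2cc(OCc3ccccc3)cc(OCc3ccccc3)c2c(=O)c1OCOC
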